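Conventions used throughout: the carbons of the bicyclic core are labelled C1–C10 (ring A = C1–C5, ring B = C1, C5–C10, shared bond C1–C5). β is the face that carries the C1 methyl group and α the opposite face.

Assumption: Rh2(S-PTAD)4 is taken to give the (1R,8R) antipode 12 drawn here; the sense of induction for this substrate is not known, and if it is the opposite, Rh2(R-PTAD)4 is used with no other change.

## The problem

Compound 26 is a daucane: a cyclopentane (ring A) trans-fused along C1–C5 to a cycloheptane (ring B), with a quaternary methyl carbon, C1, at one ring-fusion position. Seven stereocentres have to be set: C1, the tertiary isopropyl carbinol C4 (hydroxyl β), C5 (hydrogen α), C6 (isovalerate, α), the trisubstituted C8–C9 epoxide (α) and C10 (acetate, α). All three oxygen functions of ring B therefore lie on the face opposite the C1 methyl. C1 is the only centre that cannot be relayed from a neighbour. Once it is in place it can control C5 and C6 (syn addition to a C5=C6 alkene), C10 (opening of a C9–C10 epoxide), C4 (addition to a ketone beside C5) and the epoxide (delivery from a ring B hydroxyl). The late intermediates are fragile: the epoxide is acid-labile and sits beside an acyloxy carbon, and two different esters must be placed one at a time on two secondary hydroxyls. The C6 ester is β to C4, so it can be lost by elimination while C4 is a ketone, or can shift to the C4 oxygen under base. The feature that allows a short ring construction is that ring B can hold a 1,4-diene, C5=C6 and C9=C10, on either side of C1, while ring A shares C1–C5. That is the retron of a cis-divinylcyclopropane C1–C5–C10, which in turn comes from a C5 carbenoid (acceptor C4=O, donor C6=C7) adding to a C1=C10 alkene tied to it through C2 and C3.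

## Retrosynthesis

**26 ⇒ 24 + 25.** The C4–isopropyl bond is cut first. In ketone 24 the ring fusion is already trans, so the β face of C4 is closed by the C5–C6 bond and the C1 methyl; a nucleophile should enter from α and leave the hydroxyl β. Adding the isopropyl group earlier, to the enone of 12, was set aside: there C1 presents a methyl on one face and a ring carbon on the other, and an α-isopropyl group would later block the face needed for the C5=C6 addition. The price is a reagent that must add to a ketone without touching two esters (25 with CeCl3).

**24 ⇒ 20 (through 23, 22, 21).** These are functional-group changes only: the ketone comes from the silyl-protected carbinol, the isovalerate from the C6 hydroxyl, and the epoxide from the C8=C9 alkene. The order is dictated by the epoxidation, which needs the free C6 hydroxyl of 20 as its directing group, so acylation follows it. The C4 silyl ether is kept until both esters are in place so that each acylation meets only one free hydroxyl.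

**20 ⇒ 17.** Here the C5–H and C6–O bonds are cut (syn hydroboration of C5=C6), and C8=C9 is traced to a C9 selenide. Hydroboration is placed at this stage for a conformational reason. While ring B holds a second cis-locked pair 1,4 to C5=C6 (the C9=C10 alkene, its epoxide, or C8=C9), it is a boat whose α face is concave. In 17, C9 and C10 are both tetrahedral and unbridged, so ring B is a plain cycloheptene. The β face of C5=C6 is then covered by the C1 methyl and the 4β-silyloxy group. The same peroxide work-up also turns the selenide into the C8=C9 alkene.

**17 ⇒ 13 ⇒ 12.** The C9–Se and C10–O bonds come from anti opening of the 9α,10α-epoxide of 13 at C9, the carbon away from the quaternary centre. The transposition is antarafacial overall: oxygen α at C10, hydrogen lost from the β face of C8. This matches the C8 configuration that the ring-forming step delivers in 12. The 4β-carbinol of 14 is set by catalyst-controlled reduction, so the bulk that steers the hydroboration does not depend on substrate bias. Epoxidation is done on 12 itself, where the enone alkene is deactivated.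

**12 ⇒ 10 (through 11).** Cutting C1–C5 and C7–C8 and re-forming C5–C10 opens both rings at once and leads to the acyclic, achiral vinyldiazoketone 10. No other cut removes both rings and the quaternary centre in one step. The forward reaction must choose the proximal alkene, add with enantioface control, and then undergo the [3,3] shift.

**10 ⇒ 9 ⇒ 7 + 8.** The diazo group is introduced on the CH2 between carbonyl and vinyl group of 9, and 9 is cut at the C4–C5 bond into Weinreb amide 7 and allylmagnesium bromide 8. Building the same ketone by alkylating a ketone enolate that already carries the allyl group was set aside: base would remove the doubly activated proton between carbonyl and vinyl group, not a methyl proton.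

**7 ⇒ 5 + 6; 5 ⇒ 4 ⇒ 3 ⇒ 1 + 2.** The C2–C3 bond comes from alkylation of the enolate of 6 with dienyl bromide 5. The E,E-diene of 5 comes from a Wittig reaction of 1 with 2, followed by reduction and bromination. Both alkene geometries are fixed here and carried into the key step.

## Roads not taken

**Alternative 1:** A nitrile oxide cycloaddition would cut C5–C6 and the C4–O bond. Nitrile oxide A3 would add across the C4=C5 bond of cyclopentene A2 to give isoxazoline A1. Its strength is real: the tertiary C4–O bond and the C5–C6 bond are formed together, cis, with the isopropyl group already present. The chosen plan reaches the same result only through a hydroboration and a late organometallic addition. The weak points are that an intermolecular cycloaddition to a trisubstituted alkene beside a quaternary carbon is slow against nitrile oxide dimerisation, and that the facial bias rests on the small difference between a methyl and a silyloxymethyl group on C1. C1 would also have to be made enantiopure beforehand. After N–O cleavage and reduction at C6, ring B would still have to be closed at C9–C10, with the C10 carbinol configuration open. The chosen plan has the longer adjustment after ring formation, but it makes both rings and C1 in one catalytic step.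

**Alternative 2:** An enone–enediol photocycloaddition would cut C1–C10 and C5–C6, then the C6–C10 bond. Irradiation of A5 with A6 would give photoadduct A4, and glycol scission would open ring B. This road is shorter to an oxygenated hydroazulene than the chosen one, and it puts oxygen directly on C6 and C10, which the chosen plan has to install by hydroboration and by an epoxide–selenide transposition. Against it: A4 is racemic with no obvious handle for absolute control. After scission, C5 lies between the C4 and C6 carbonyls, so the ring fusion is enolised and three ketones must be told apart. Hydride attack anti to the C1 methyl would give the wrong (β) alcohol at C10, and the C8=C9 unsaturation needed for the epoxide is absent. The chosen plan keeps a C9=C10 alkene as the handle for C8–C10 and takes its absolute configuration from a catalyst.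

**Alternative 3:** A Nozaki–Hiyama–Kishi closure would cut C9–C10. Iodo aldehyde A8 with CrCl2 and catalytic NiCl2 would give allylic alcohol A7. Its endgame is better than the chosen one: A7 is two steps (directed epoxidation, acetylation) from the target, all ring A centres and the isovalerate are in place, and no organometallic reagent meets an ester-bearing ketone. The difficulty is moved into A8. It needs a cyclopentane with three contiguous stereocentres including the formyl-bearing quaternary C1, a C6 stereocentre in the side chain and a Z-trisubstituted vinyl iodide, made by a long linear sequence. The closure itself forms a seven-membered ring at a neopentyl aldehyde with excess divalent chromium, and the C10 configuration is not predictable. The chosen plan spends its steps after the ring construction, but reaches the bicycle in seven steps from commercial materials.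

Key step: step 7

## Route

Step 1
Reactants: 1 (E)-but-2-enal; 2 ethyl 2-(triphenylphosphoranylidene)propanoate
Product: 3 ethyl (2E,4E)-2-methylhexa-2,4-dienoate
Conditions: CH2Cl2, rt
Reagents that add atoms: none
Why: Wittig olefination with a stabilised ylide, E-selective at the new trisubstituted alkene; it assembles the carbons that become C2, C1 (with its methyl), C10, C9 and C8 (with its methyl).

Step 2
Reactants: 3 ethyl (2E,4E)-2-methylhexa-2,4-dienoate
Product: 4 (2E,4E)-2-methylhexa-2,4-dien-1-ol
Conditions: iBu2AlH (2.2 equiv), CH2Cl2, −78 → 0 °C; aq potassium sodium tartrate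
Reagents that add atoms: none
Why: 1,2-reduction of a conjugated ester to the allylic alcohol by an aluminium hydride; no conjugate reduction at low temperature and both alkene geometries are kept.

Step 3
Reactants: 4 (2E,4E)-2-methylhexa-2,4-dien-1-ol
Product: 5 (2E,4E)-1-bromo-2-methylhexa-2,4-diene
Conditions: PBr3 (0.4 equiv), Et2O, −10 °C; used crude
Reagents that add atoms: phosphorus tribromide, BrP(Br)Br
Why: Bromination of a primary allylic alcohol through its phosphite ester (SN2); the conjugated primary bromide is the stable regioisomer and is used at once to avoid allylic scrambling.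

Step 4
Reactants: 5 (2E,4E)-1-bromo-2-methylhexa-2,4-diene; 6 N-methoxy-N-methylacetamide
Product: 7 (4E,6E)-N-methoxy-N,4-dimethylocta-4,6-dienamide
Conditions: LiN(iPr)2, THF, −78 °C; then 5, −78 → 0 °C
Reagents that add atoms: none
Why: Enolate alkylation of a Weinreb amide with a primary allylic bromide (SN2 at CH2); it forms the C2–C3 bond and leaves an acyl group that can be turned into a ketone without over-addition.

Step 5
Reactants: 7 (4E,6E)-N-methoxy-N,4-dimethylocta-4,6-dienamide; 8 allylmagnesium bromide
Product: 9 (7E,9E)-7-methylundeca-1,7,9-trien-4-one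
Conditions: THF, −78 → −20 °C; aq NH4Cl at −20 °C
Reagents that add atoms: none
Why: Weinreb ketone synthesis; the chelated tetrahedral intermediate stops at mono-addition, and a cold, weakly acidic quench keeps the β,γ-alkene out of conjugation.

Step 6
Reactants: 9 (7E,9E)-7-methylundeca-1,7,9-trien-4-one
Product: 10 (7E,9E)-3-diazo-7-methylundeca-1,7,9-trien-4-one
Conditions: 4-acetamidobenzenesulfonyl azide, DBU, MeCN, 0 °C; kept cold, used at once
Reagents that add atoms: 4-acetamidobenzenesulfonyl azide, CC(=O)Nc1ccc(cc1)S(=O)(=O)N=[N+]=[N-]
Why: Regitz diazo transfer to the doubly activated CH2 between carbonyl and vinyl group, the usual entry to vinyldiazo carbonyl compounds; the methyl-side α-protons are far less acidic and do not compete.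

Step 7
Reactants: 10 (7E,9E)-3-diazo-7-methylundeca-1,7,9-trien-4-one
Product: 12 (3aR,6R)-3a,6-dimethyl-3,3a,6,7-tetrahydroazulen-1(2H)-one, via divinylcyclopropane 11 (not isolated)
Conditions: Rh2(S-PTAD)4 (dirhodium tetrakis[(S)-(1-adamantyl)(N-phthalimido)acetate], 1 mol %), 2,2-dimethylbutane, −40 °C → rt, slow addition of 10; then toluene, 80 °C
Reagents that add atoms: none
Why: The dirhodium tetracarboxylate takes nitrogen from 10 and gives a vinylcarbenoid at C5 (donor C6=C7, acceptor C4=O), which adds to the tethered C1=C10 alkene; this intramolecular cyclopropanation closes ring A as the five-membered ring of a bicyclo[3.1.0]hexan-2-one (bonds C5–C1 and C5–C10), the proximal alkene being chosen because only it gives a five-membered ring. The addition is stereospecific, so the E geometry of C1=C10 places the C10 propenyl group on the cyclopropane face of the C1 methyl and the C5 vinyl group, and 11 is a cis-divinylcyclopropane. A [3,3] sigmatropic shift through the only possible (boat) transition state then joins C7 to C8 and breaks C5–C10, closing ring B by ring expansion to the cyclohepta-1,4-diene (divinylcyclopropane–cycloheptadiene rearrangement). C1 is set by the chiral carboxylate ligands, which choose the face of C1=C10 that the carbenoid attacks; C8 follows from C1 through the boat, in which the E-methyl of the propenyl terminus points outwards, so H8 ends cis to the C1 methyl. The closest known reaction type is the tandem cyclopropanation–Cope rearrangement of rhodium vinylcarbenoids with dienes, a formal (4+3) cycloaddition, in its intramolecular form. The step needs reaction at the carbenoid carbon and not at the vinyl terminus, and cyclopropanation in preference to C–H insertion, which a hydrocarbon solvent, a carboxylate catalyst and the short tether secure; it also needs enantioface control, for which the phthalimido carboxylate is chosen because ketone acceptors respond to it better than to prolinate catalysts. Because the C1 methyl must take the flagpole position of the boat, the shift is expected to need warming, which is why the mixture is heated before work-up.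

Step 8
Reactants: 12 (3aR,6R)-3a,6-dimethyl-3,3a,6,7-tetrahydroazulen-1(2H)-one
Product: 13 epoxy enone: 12 with C9=C10 converted into the 9α,10α-epoxide (C4 ketone, C5=C6, 1β-methyl, 8α-methyl)
Conditions: mCPBA, NaHCO3, CH2Cl2, 0 °C
Reagents that add atoms: 3-chloroperoxybenzoic acid, OOC(=O)c1cccc(Cl)c1
Why: Prilezhaev epoxidation, chemoselective for the isolated C9=C10 alkene because C5=C6 is deactivated by the carbonyl group; the peracid should approach anti to the C1 methyl, which stands pseudo-axially over the β face next to C10, and so place the oxygen α.

Step 9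
Reactants: 13 epoxy enone (9α,10α-epoxide, C4 ketone, C5=C6)
Product: 14 (4S) allylic alcohol: 13 with the C4 ketone reduced to the 4β-hydroxyl
Conditions: (R)-Me-CBS oxazaborolidine [(R)-1-methyl-3,3-diphenyltetrahydro-1H,3H-pyrrolo[1,2-c][1,3,2]oxazaborole] (20 mol %), catecholborane, toluene, −78 °C
Reagents that add atoms: none
Why: Corey–Bakshi–Shibata 1,2-reduction of an enone with the alkenyl side as the large group; the (R)-catalyst delivers hydride to the α face of C4 and sets the 4β-carbinol under catalyst control, and the epoxide is inert to the borane at this temperature.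

Step 10
Reactants: 14 (4S) allylic alcohol (4β-OH, 9α,10α-epoxide, C5=C6)
Product: 15 tert-butyldimethylsilyl ether of 14 (4β-OTBS)
Conditions: TBSCl, imidazole, DMAP (cat.), DMF, rt
Reagents that add atoms: tert-butyldimethylsilyl chloride, CC(C)(C)[Si](C)(C)Cl
Why: Imidazole-mediated silylation of a secondary alcohol; the ether masks C4 through eight steps and its bulk on the β face later steers the hydroboration of C5=C6.

Step 11
Reactants: 15 silyl ether (4β-OTBS, 9α,10α-epoxide, C5=C6)
Product: 16 hydroxy selenide: 9β-phenylselanyl, 10α-hydroxyl, 8α-methyl, 4β-OTBS, C5=C6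
Conditions: PhSeSePh, NaBH4, EtOH, rt → 60 °C
Reagents that add atoms: diphenyl diselenide, c1ccc(cc1)[Se][Se]c1ccccc1
Why: Epoxide opening by benzeneselenolate (first half of the Sharpless epoxide-to-allylic-alcohol transposition): SN2 with inversion at C9, the carbon away from the quaternary centre, gives the 9β-selenide and the 10α-alcohol; it also leaves ring B with C5=C6 as its only rigid unit.

Step 12
Reactants: 16 hydroxy selenide (9β-SePh, 10α-OH)
Product: 17 acetate of 16 (10α-OAc, 9β-SePh, 4β-OTBS, C5=C6)
Conditions: Ac2O, Et3N, DMAP, CH2Cl2, rt
Reagents that add atoms: acetic anhydride, CC(=O)OC(C)=O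
Why: DMAP-catalysed acetylation of the only free hydroxyl; it installs the final C10 acetate and keeps this oxygen distinct from the C6 hydroxyl made in the next step.

Step 13
Reactants: 17 acetate (10α-OAc, 9β-SePh, 4β-OTBS, C5=C6)
Product: 20 6α-hydroxy-10α-acetoxy-4β-silyloxy-8-ene (5α-H; C8=C9 with the methyl on C8), via alkylborane 18 (not isolated), via selenoxide 19 (not isolated)
Conditions: BH3·THF (3 equiv), THF, 0 °C → rt; then NaBO3·4H2O, H2O, rt; then 30% H2O2, pyridine, 0 °C → rt
Reagents that add atoms: borane–tetrahydrofuran, B.C1CCOC1 (boron only in 18); hydrogen peroxide, also delivered as sodium perborate, OO (the C6 oxygen of 20 and the Se=O oxygen of 19)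
Why: Brown hydroboration–oxidation: syn, anti-Markovnikov addition with boron at C6, from the α face because the β face of C5=C6 is covered by the C1 methyl and the allylic 4β-silyloxy group (anti to the allylic oxygen), which sets 5α-H (trans fusion) and 6α-OH with retention on oxidation. The same peroxide oxidises the selenide to selenoxide 19, whose syn elimination takes the 8β-hydrogen, away from the acetoxy-bearing carbon, and gives the C8=C9 allylic acetate.

Step 14
Reactants: 20 6α-hydroxy-10α-acetoxy-4β-silyloxy-8-ene
Product: 21 8α,9α-epoxide of 20 (8β-methyl, 6α-OH, 10α-OAc, 4β-OTBS)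
Conditions: VO(acac)2 (5 mol %), tBuOOH, CH2Cl2, 0 °C → rt
Reagents that add atoms: tert-butyl hydroperoxide, CC(C)(C)OO
Why: Vanadium-catalysed hydroxyl-directed epoxidation; the homoallylic 6α-hydroxyl binds the metal peroxide and delivers oxygen to the α face of C8=C9, which leaves the C8 methyl β.

Step 15
Reactants: 21 epoxy alcohol (6α-OH, 8α,9α-epoxide, 10α-OAc, 4β-OTBS)
Product: 22 6α-(3-methylbutanoate) of 21
Conditions: 3-methylbutanoic anhydride, Et3N, DMAP, CH2Cl2, rt
Reagents that add atoms: 3-methylbutanoic anhydride, CC(C)CC(=O)OC(=O)CC(C)C
Why: DMAP-catalysed acylation of the only free hydroxyl; neutral to weakly basic conditions leave the epoxide and the acetate alone.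

Step 16
Reactants: 22 diester silyl ether (4β-OTBS)
Product: 23 4β-alcohol: 22 without the silyl group
Conditions: HF·pyridine, pyridine, THF, 0 °C → rt
Reagents that add atoms: none
Why: Fluoride-mediated desilylation under buffered, non-basic conditions; no alkoxide is formed, so the C6 ester does not shift to C4, and pyridine-buffered HF is tolerated by trialkyl epoxides.

Step 17
Reactants: 23 4β-alcohol (6α-isovalerate, 8α,9α-epoxide, 10α-acetate)
Product: 24 C4 ketone (5α-H, 6α-isovalerate, 8α,9α-epoxide, 10α-acetate)
Conditions: Dess–Martin periodinane, NaHCO3, CH2Cl2, 0 °C → rt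
Reagents that add atoms: none
Why: Dess–Martin oxidation of a secondary alcohol under buffered neutral conditions, which should neither epimerise C5 nor eliminate the β-acyloxy group.

Step 18
Reactants: 24 C4 ketone; 25 isopropylmagnesium chloride
Product: 26 (1S,4R,5S,6S,8R,9S,10S)-10-acetoxy-8,9-epoxy-4-hydroxydaucan-6-yl 3-methylbutanoate (CNP0137153.1)
Conditions: CeCl3 (anhydrous), THF; 25, −78 °C; then 24, −78 °C; aq NH4Cl
Reagents that add atoms: none
Why: Imamoto organocerium 1,2-addition: the weakly basic reagent adds to the ketone faster than to esters and with little enolisation. It should enter from the α face, anti to the C5–C6 bond and the C1 methyl that close the β face of ring A (as for D-ring ketones of trans-hydrindanes), giving the 4β-hydroxyl.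

## Compound list

1 | (E)-but-2-enal | C/C=C/C=O | starting material
2 | ethyl 2-(triphenylphosphoranylidene)propanoate | CCOC(=O)C(C)=P(c1ccccc1)(c1ccccc1)c1ccccc1 | starting material
3 | ethyl (2E,4E)-2-methylhexa-2,4-dienoate | CCOC(=O)/C(C)=C/C=C/C | intermediate
4 | (2E,4E)-2-methylhexa-2,4-dien-1-ol | OC/C(C)=C/C=C/C | intermediate
5 | (2E,4E)-1-bromo-2-methylhexa-2,4-diene | BrC/C(C)=C/C=C/C | intermediate
6 | N-methoxy-N-methylacetamide | CC(=O)N(C)OC | starting material
7 | (4E,6E)-N-methoxy-N,4-dimethylocta-4,6-dienamide | CON(C)C(=O)CC/C(C)=C/C=C/C | intermediate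
8 | allylmagnesium bromide | C=CC[Mg]Br | starting material
9 | (7E,9E)-7-methylundeca-1,7,9-trien-4-one | C=CCC(=O)CC/C(C)=C/C=C/C | intermediate
10 | (7E,9E)-3-diazo-7-methylundeca-1,7,9-trien-4-one | C=CC(=[N+]=[N-])C(=O)CC/C(C)=C/C=C/C | intermediate
11 | 1-ethenyl-5-methyl-6-[(E)-prop-1-enyl]bicyclo[3.1.0]hexan-2-one, with vinyl, propenyl and methyl all on one face of the cyclopropane (not isolated) | C=C[C@@]12C(=O)CC[C@]1(C)[C@H]2/C=C/C | intermediate
12 | (3aR,6R)-3a,6-dimethyl-3,3a,6,7-tetrahydroazulen-1(2H)-one (C4 ketone, C5=C6, C9=C10, 1β-methyl, 8α-methyl) | C[C@H]1C=C[C@@]2(C)CCC(=O)C2=CC1 | intermediate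
13 | 9α,10α-epoxide of 12 (C4 ketone, C5=C6) | O1[C@@H]2[C@H]1[C@H](C)CC=C3[C@]2(C)CCC3=O | intermediate
14 | (4S)-4β-hydroxy-9α,10α-epoxy-5-ene | O1[C@@H]2[C@H]1[C@H](C)CC=C3[C@]2(C)CC[C@@H]3O | intermediate
15 | 4β-(tert-butyldimethylsilyloxy)-9α,10α-epoxy-5-ene | O1[C@@H]2[C@H]1[C@H](C)CC=C3[C@]2(C)CC[C@@H]3O[Si](C)(C)C(C)(C)C | intermediate
16 | 9β-(phenylselanyl)-4β-(tert-butyldimethylsilyloxy)-5-en-10α-ol | O[C@@H]1[C@@H]([Se]c2ccccc2)[C@H](C)CC=C3[C@]1(C)CC[C@@H]3O[Si](C)(C)C(C)(C)C | intermediate
17 | 10α-acetate of 16 | CC(=O)O[C@@H]1[C@@H]([Se]c2ccccc2)[C@H](C)CC=C3[C@]1(C)CC[C@@H]3O[Si](C)(C)C(C)(C)C | intermediate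
18 | C6α-borane of 17 (5α-H; not isolated) | CC(=O)O[C@@H]1[C@@H]([Se]c2ccccc2)[C@H](C)C[C@H](B)[C@@H]3[C@]1(C)CC[C@@H]3O[Si](C)(C)C(C)(C)C | intermediate
19 | 6α-hydroxy-9β-phenylseleninyl compound (selenoxide; not isolated) | CC(=O)O[C@@H]1[C@@H]([Se](=O)c2ccccc2)[C@H](C)C[C@H](O)[C@@H]3[C@]1(C)CC[C@@H]3O[Si](C)(C)C(C)(C)C | intermediate
20 | 10α-acetoxy-4β-(tert-butyldimethylsilyloxy)-8-en-6α-ol (5α-H) | CC(=O)O[C@@H]1C=C(C)C[C@H](O)[C@@H]2[C@]1(C)CC[C@@H]2O[Si](C)(C)C(C)(C)C | intermediate
21 | 8α,9α-epoxide of 20 | CC(=O)O[C@@H]1[C@@H]2O[C@]2(C)C[C@H](O)[C@@H]3[C@]1(C)CC[C@@H]3O[Si](C)(C)C(C)(C)C | intermediate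
22 | 6α-(3-methylbutanoate) of 21 | CC(=O)O[C@@H]1[C@@H]2O[C@]2(C)C[C@H](OC(=O)CC(C)C)[C@@H]3[C@]1(C)CC[C@@H]3O[Si](C)(C)C(C)(C)C | intermediate
23 | 4β-alcohol from 22 | CC(=O)O[C@@H]1[C@@H]2O[C@]2(C)C[C@H](OC(=O)CC(C)C)[C@@H]3[C@]1(C)CC[C@@H]3O | intermediate
24 | C4 ketone from 23 | CC(=O)O[C@@H]1[C@@H]2O[C@]2(C)C[C@H](OC(=O)CC(C)C)[C@@H]3[C@]1(C)CCC3=O | intermediate
25 | isopropylmagnesium chloride | CC(C)[Mg]Cl | starting material
26 | (1S,4R,5S,6S,8R,9S,10S)-10-acetoxy-8,9-epoxy-4-hydroxydaucan-6-yl 3-methylbutanoate | CC(=O)O[C@@H]1[C@@H]2O[C@]2(C)C[C@H](OC(=O)CC(C)C)[C@@H]2[C@]1(C)CC[C@@]2(O)C(C)C | target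

## Step count and least certain steps

Total step count: 18. Longest linear sequence: 18 steps (1 → 26); 2, 6, 8 and 25 are commercial.

**Step 7 (key step).** The most likely failure is weak enantioface discrimination in the cyclopropanation, because a ketone acceptor is held less firmly by the catalyst than an ester. A second concern is a slow [3,3] shift (the C1 methyl in the flagpole position), which on long heating would let the cyclopropane epimerise by homolysis. Fallback: give up catalyst control of C1 and separate under reagent control. From 10, Rh2(OAc)4 gives the racemic dienone, that is 12 together with its enantiomer, ent-dienone F1. Epoxidation as in step 8 gives 13 together with ent-epoxy enone F2. The (R)-oxazaborolidine reduction of step 9 then turns the two enantiomers into diastereomers, 14 and the (4S) alcohol of the enantiomeric skeleton F3. These differ in the relation of the carbinol to the C1 methyl and are separated by chromatography. The route is rejoined at 14.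

**Step 13.** The most likely failure is poor facial selectivity in the delivery of H–B, leading to cis ring fusion, since in a seven-membered ring the α face is flanked by ring carbons. Lesser risks are slow reduction of the acetate by borane and epoxidation of the new alkene by peroxyseleninic acid. Fallback: correct C5 and C6 thermodynamically. The fallback sets out from crude 20 (mixed with its C5,C6 epimer). Dess–Martin oxidation gives the C6 ketone F4, in which C5 is epimerisable and is equilibrated with DBU to the trans-fused isomer, expected to be the more stable one for a carbonyl group in the seven-membered ring. Single-electron reduction (SmI2, H2O, Et3N), which favours the equatorial alcohol, returns 20.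

**Step 8.** The likely failure is epoxidation on the wrong face: ring B of 12 is a boat whose α face is concave, so the peracid may prefer the β face in spite of the C1 methyl. Fallback: reverse the facial outcome through a halohydrin. From 12, N-bromosuccinimide in wet dimethoxyethane puts bromine on the face the electrophile prefers and water on the other, giving the trans bromohydrin, 10β-bromo-9α-hydroxy enone F5 (whichever carbon water attacks, the oxygen is α). K2CO3 in methanol closes it to 13.

**Step 18.** The likely failure is enolisation towards C5 followed by loss of the C6 ester by β-elimination, or attack of the reagent on an ester. Fallback: carry C6 as an ether through the addition and acylate last. From 20, 4-methoxybenzyl trichloroacetimidate with catalytic Sc(OTf)3 gives the C6 4-methoxybenzyl ether F6. Buffered Bu4NF removes the C4 silyl group to give alcohol F7, and Dess–Martin oxidation gives the β-alkoxy ketone F8. Isopropylmagnesium chloride with CeCl3 gives the tertiary alcohol F9, and DDQ frees the C6 hydroxyl to give diol F10. VO(acac)2 with tBuOOH gives the epoxy diol F11, and 3-methylbutanoic anhydride with DMAP acylates only the secondary hydroxyl to give 26.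

**Step 6.** The likely failure is base-induced migration of the β,γ-alkene into conjugation during diazo transfer, and cyclisation of the terminal vinyldiazo compound to a pyrazole on standing. Fallback: introduce the diazo group before the vinyl group. From 7, MeMgBr gives the methyl ketone F12. LiN(SiMe3)2 with 2,2,2-trifluoroethyl trifluoroacetate gives the trifluoroacetyl diketone F13, and methanesulfonyl azide with Et3N gives the terminal diazoketone F14 (detrifluoroacetylative diazo transfer). DBU-mediated aldol addition to acetaldehyde gives the hydroxy diazoketone F15, and dehydration with POCl3 and Et3N gives 10.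

## Further compounds

F1 | step 7 | (3aS,6S)-3a,6-dimethyl-3,3a,6,7-tetrahydroazulen-1(2H)-one (enantiomer of 12) | C[C@@H]1C=C[C@]2(C)CCC(=O)C2=CC1
F2 | step 7 | enantiomer of epoxy enone 13 | O1[C@H]2[C@@H]1[C@@H](C)CC=C3[C@@]2(C)CCC3=O
F3 | step 7 | (4S) alcohol of the enantiomeric skeleton (diastereomer of 14) | O1[C@H]2[C@@H]1[C@@H](C)CC=C3[C@@]2(C)CC[C@@H]3O
F4 | step 13 | 10α-acetoxy-4β-(tert-butyldimethylsilyloxy)-8-en-6-one (5α-H) | CC(=O)O[C@@H]1C=C(C)CC(=O)[C@@H]2[C@]1(C)CC[C@@H]2O[Si](C)(C)C(C)(C)C
F5 | step 8 | 10β-bromo-9α-hydroxy enone (C4 ketone, C5=C6) | Br[C@H]1[C@H](O)[C@H](C)CC=C2[C@]1(C)CCC2=O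
F6 | step 18 | 6α-(4-methoxybenzyl) ether of 20 | CC(=O)O[C@@H]1C=C(C)C[C@H](OCc3ccc(OC)cc3)[C@@H]2[C@]1(C)CC[C@@H]2O[Si](C)(C)C(C)(C)C
F7 | step 18 | 4β-alcohol from F6 | CC(=O)O[C@@H]1C=C(C)C[C@H](OCc3ccc(OC)cc3)[C@@H]2[C@]1(C)CC[C@@H]2O
F8 | step 18 | C4 ketone from F7 | CC(=O)O[C@@H]1C=C(C)C[C@H](OCc3ccc(OC)cc3)[C@@H]2[C@]1(C)CCC2=O
F9 | step 18 | 4β-hydroxy-4α-isopropyl compound from F8 | CC(=O)O[C@@H]1C=C(C)C[C@H](OCc3ccc(OC)cc3)[C@@H]2[C@]1(C)CC[C@@]2(O)C(C)C
F10 | step 18 | 10α-acetoxy-8-ene-4β,6α-diol | CC(=O)O[C@@H]1C=C(C)C[C@H](O)[C@@H]2[C@]1(C)CC[C@@]2(O)C(C)C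
F11 | step 18 | 10α-acetoxy-8α,9α-epoxy-4β,6α-diol | CC(=O)O[C@@H]1[C@@H]2O[C@]2(C)C[C@H](O)[C@@H]3[C@]1(C)CC[C@@]3(O)C(C)C
F12 | step 6 | (5E,7E)-6-methylnona-5,7-dien-2-one | CC(=O)CC/C(C)=C/C=C/C
F13 | step 6 | (7E,9E)-1,1,1-trifluoro-8-methylundeca-7,9-diene-2,4-dione | FC(F)(F)C(=O)CC(=O)CC/C(C)=C/C=C/C
F14 | step 6 | (5E,7E)-1-diazo-6-methylnona-5,7-dien-2-one | [N-]=[N+]=CC(=O)CC/C(C)=C/C=C/C
F15 | step 6 | (7E,9E)-3-diazo-2-hydroxy-7-methylundeca-7,9-dien-4-one | CC(O)C(=[N+]=[N-])C(=O)CC/C(C)=C/C=C/C
A1 | alternative 1 | cyclopentane-fused isoxazoline with C1, C4 and C5 set | CC(C)[C@]12CC[C@](C)(CO[Si](C)(C)C(C)(C)C)[C@H]1C(C/C(C)=C\I)=NO2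
A2 | alternative 1 | 1-isopropyl-3-methyl-3-(tert-butyldimethylsilyloxymethyl)cyclopentene | CC(C)C1=C[C@@](C)(CO[Si](C)(C)C(C)(C)C)CC1
A3 | alternative 1 | (Z)-4-iodo-3-methylbut-3-enenitrile oxide | [O-][N+]#CC/C(C)=C\I
A4 | alternative 2 | tricyclic photoadduct with quaternary C1 and masked C6–C10 diol | C[Si](C)(C)O[C@]12C[C@H](C)C[C@@]1(O[Si](C)(C)C)[C@@H]3C(=O)CC[C@]23C
A5 | alternative 2 | 3-methylcyclopent-2-en-1-one | CC1=CC(=O)CC1
A6 | alternative 2 | 4-methyl-1,2-bis(trimethylsilyloxy)cyclopent-1-ene | CC1CC(O[Si](C)(C)C)=C(O[Si](C)(C)C)C1
A7 | alternative 3 | bicyclic allylic alcohol (10α-OH, C8=C9, 6α-isovalerate) | O[C@@H]1C=C(C)C[C@H](OC(=O)CC(C)C)[C@@H]2[C@]1(C)CC[C@@]2(O)C(C)C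
A8 | alternative 3 | Z-vinyl iodide aldehyde (C10 formyl on C1, iodide on C9) | O=C[C@@]1(C)CC[C@@](O)(C(C)C)[C@@H]1[C@@H](OC(=O)CC(C)C)C/C(C)=C\I
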